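The constants used here stand for no real mixture; the rest is arithmetic.

In a one-step world one reagent buys one substrate, and the charges allow 70.0% of target. This flask has a further step, which spends a second reagent on each target.

substrate 0.010 M; reagent in the second phase 0.700 equiv; time 25 min; volume of the second phase over the first 0.50

    target → over-reaction product (k1 = 4.8 × 10⁻⁵ min⁻¹)
    reagent in the reaction phase ⇌ dormant form (K2 = 0.82, k2 = 0.76 min⁻¹)
    substrate + reagent in the reaction phase ⇌ target (K3 = 75 L mol⁻¹, k3 = 100 L mol⁻¹ min⁻¹)
    reagent in the reaction phase ⇌ reagent in the second phase, rate k4*([reagent in the reaction phase] - [reagent in the second phase]/K4) per volume of the first phase (K4 = 0.50, k4 = 0.14 min⁻¹)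
    reagent in the reaction phase + target → over-reacted product (k5 = 140 L mol⁻¹ min⁻¹)

- in the second phase: reagent in the second phase; everything else is in the first
- charges count per volume of the first phase; a concentration in a rate is the amount of a species over the volume of its own phase; every rate counts per litre of the first phase
- run time (flask): 25 min

* how much target there is at 25 min, in percent of the substrate charged
* part of the substrate charged that has reacted at 25 min

1. Reagent is the limiting reagent: I open the books with 0.00700 M, less than the substrate. Over-reacted product holds two reagents per substrate, so the books close, with all reagent ended there, at a conversion of 35.0%.

2. Let c be c(reagent in the reaction phase). The exchanges are quick: transfer has a half-life of 1.24 min and dormant form relaxes in 0.411 min, both short against 25 min. So I treat them as balanced.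

3. Each unit of c then brings dormant form and second-phase reagent along, giving 2.07 units.

4. Target adds g units, where g is the binding constant times c(substrate). I replace the substrate curve by its mean between the charge and the closing value: 0.619. Open reagent is therefore W = S c, with 2.69.

5. Each over-reaction removes two units from W, at a rate proportional to c squared. W therefore decays second-order, to the charge over one plus N. I call N the drain number: twice the over-reaction constant, times g, over S squared, times charge and time, here 4.19.

6. Closing the books gives 3.10% target and 31.4% reacted. Target's loss by the first step is negligible, with a half-life of 240 h.

7. Checking the mean: substrate held at its closing value gives 30.3% reacted, and held at the charge 32.1%. My clock starts at once, though the second-phase reagent has a half-life of 1.24 min, so I expect to land high.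

The forecast gives 3% of target and 30.5% reacted, 0.90 percentage points below my figure, saying “over-reaction slowly drains it”.

The simulation gives 3.19% of target and 29.9% reacted.

That conversion is lower than my reckoning with substrate held at its closing value, and 1.5 points below my figure. The neighbour flask has 0.0060 M of substrate, with the same equivalents and time. There S becomes 2.44, and N, scaled from 4.19, becomes 1.83. The books then close on 3.76% target and 26.4% reacted. The neighbour flask gives 3.73% of target and 24.7% reacted.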